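The readings were generated by integration from invented constants, noise included.

Choose the temperature of the next flask by the selectivity factor s, together with how far the run has gone in its time.

| setting | ash | birch | delta | alpha | epsilon | zeta | eta | gamma |
|---|---|---|---|---|---|---|---|---|
| left-handed substrate | 0.17 M | 0.38 M | 0.25 M | 0.25 M | 0.25 M | 0.25 M | 0.25 M | 0.25 M |
| right-handed substrate | 0.17 M | 0.38 M | 0.25 M | 0.25 M | 0.25 M | 0.25 M | 0.25 M | 0.25 M |
| gas | 72 mM (held) | 72 mM (held) | 72 mM (held) | 72 mM (held) | 72 mM (held) | 72 mM (held) | 72 mM (held) | 72 mM (held) |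
| temperature | 55 °C | 88 °C | 90 °C | 40 °C | 100 °C | 80 °C | 45 °C | 60 °C |
| remark | run made earlier | run made earlier |  |  |  |  |  |  |
| time |  |  | 2.0 d | 2.0 d | 2.0 d | 2.0 d | 2.0 d | 2.0 d |

| run | time / h | left-handed product / % | right-handed product / % |
|---|---|---|---|
| ash | 3.00 | 4 | 0 |
| ash | 10.0 | 9 | 1 |
| ash | 15.0 | 14 | 0 |
| ash | 25.0 | 15 | 3 |
| ash | 40.0 | 31 | 2 |
| ash | 50.0 | 33 | 3 |
| birch | 2.00 | 5 | 0 |
| birch | 4.00 | 16 | 4 |
| birch | 6.00 | 24 | 6 |
| birch | 8.00 | 31 | 5 |
| birch | 10.0 | 33 | 5 |
| birch | 12.0 | 39 | 10 |

(standard deviation of a reading: 2 percentage points)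

- reagent is single-handed; left-handed substrate and right-handed substrate are mirror images of each other, charged as a racemate, each of them at the stated concentration
- at the start none of the gas is in solution
- the handed part of reagent does not stay in what it makes, so the products of the two hands are mirror images too

- the flasks by excess of left-handed product over right-handed product, highest first, at 2.0 d (delta / alpha / epsilon / zeta / eta / gamma)
- the excess of left-handed product over right-handed product of the flask you put first, at 2.0 d
- the excess of left-handed product over right-handed product of the flask you put last, at 2.0 d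

Take the gas transfer as settled, with c(reagent) held near saturation. Each hand then falls pseudo-first-order. Both hands meet the same c(reagent) at each moment, so that level and the time cancel in one ratio. Define s as the ln of the part of left-handed substrate still there, divided by the ln of the part of right-handed substrate still there. Each reading counts both hands together, so take twice the reading as the share of its own hand used. From the last readings:

s(ash) = 17.4

s(birch) = 6.79

The right-handed reading of ash, 3%, is good to 2 percentage points, so s(ash) is loose. Still, s is lower in the hotter run.

Now reckon delta, which stands just above birch, with birch's numbers. A first-order rate constant does not depend on the charge.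

left-hand rate constant k = 0.126 h⁻¹

left-hand half-life = 5.49 h

That is far shorter than 2.0 d, so count the left hand as used. The right hand runs slower by s:

part of right hand left, r = 41.0%

excess = r/(2 − r) = 25.8%

Ash read 83.3% at 50.0 h. So go cooler than ash, and run alpha next, at 40 °C.

The forecast gives alpha > eta > gamma > zeta > delta > epsilon, with 91% first and 8.5% last, "because selectivity drops and the slow hand catches up". For delta it says 24, below my figure.

The flasks give alpha > eta > gamma > zeta > delta > epsilon, with 91.6% first and 6.14% last.

    reagent + left-handed substrate → left-handed product (k = 0.00732 M⁻¹ min⁻¹, Ea = 61.0 kJ mol⁻¹)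
    reagent + right-handed substrate → right-handed product (k = 4.82 × 10⁻⁴ M⁻¹ min⁻¹, Ea = 86.0 kJ mol⁻¹)
    gas ⇌ reagent, rate k3*(csat - [reagent]) (kL = 0.0389 min⁻¹)
    2 reagent → self-condensation product (k = 0.00262 M⁻¹ min⁻¹, Ea = 83.0 kJ mol⁻¹)
    reagent ⇌ dormant form (K = 7.33, k = 5.70 × 10⁻⁴ min⁻¹, Ea = 111 kJ mol⁻¹, ΔH = −35.0 kJ mol⁻¹)
    (constants at 60 °C)

Delta ended with 0.039% of its left-handed substrate and 34% of its right-handed substrate, so its ratio of rates s is 7.28, with c(reagent) at 0.0644 M against 72 mM at saturation and an excess of 20.2%. Gamma ended with 24% and 91% of the same two, so its s is 15.1, and its excess is 78.9%.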